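## Retrosynthetic overview

1. Prinsepiol is a cis-fused 3,7-dioxabicyclo[3.3.0]octane of C2 symmetry. The bridgeheads C1/C5 are quaternary C–OH carbons, and each benzylic carbon C2/C6 carries its aryl group on the convex face, cis to the neighbouring bridgehead oxygen. Without the aryl groups, C2 and C6 are two equivalent lactol carbons, each flanked by a ring oxygen (O3/O7) and by a carbon that bears no hydrogen; the route rests on this.
2. The last C–C bonds are C2–aryl and C6–aryl, made together from the 2,6-diacetoxy-1,5-bis(trimethylsilyloxy) bicycle and a diarylzinc (step 10). No ring is formed there; both tetrahydrofuran rings are already in place.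
3. The bis(lactol acetate) comes from the 1,5-dihydroxy-2,6-dione (bis-lactone) by silylation and reductive acetylation. The C1–C5 diol of the bis-lactone is the diol of L-tartaric acid.
4. Ring order: dioxolane of the tartrate acetonide (temporary), then ring 2 (C5–C6–O7–C8–C1) by lactonisation in step 2, then ring 1 (C1–C2–O3–C4–C5) by aldol–lactonisation in step 4, then removal of the dioxolane in step 5.
5. The tartrate C–H centre left untouched in step 2 fixes the first quaternary centre (C1) through lactonisation. It is itself made the second quaternary centre (C5) in step 4, with retention enforced by the cis ring fusion. The aryl unit comes from 4-bromo-2-methoxyphenol, two molecules per zinc atom.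

Key step: step 10

Remark on the chemistry: dimethyl L-tartrate is bought as its acetonide and formaldehyde is used as the monomer from cracked paraformaldehyde. The face on which formaldehyde adds to the monocyclic enolate in step 2 is not relied upon, because that carbon is made C(CH2OH)2 before its configuration is fixed by lactonisation.

## Route

Step 1
Reactants: 1 dimethyl (4R,5R)-2,2-dimethyl-1,3-dioxolane-4,5-dicarboxylate
Product: 2 (4R,5R)-5-(methoxycarbonyl)-2,2-dimethyl-1,3-dioxolane-4-carboxylic acid
Conditions: KOH (1.0 equiv), MeOH, 0 °C to rt; then aq. HCl, pH 2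
Reagents that add atoms: potassium hydroxide, [K+].[OH-]
Why: Saponification of one of two homotopic methyl esters with one equivalent of hydroxide (the carboxylate formed slows the second hydrolysis) should give a single half-ester without touching either C–H stereocentre.

Step 2
Reactants: 2 (4R,5R)-5-(methoxycarbonyl)-2,2-dimethyl-1,3-dioxolane-4-carboxylic acid; 3 formaldehyde
Product: 6 3-C-(hydroxymethyl)-2,3-O-isopropylidene-D-erythrono-1,4-lactone, via hydroxymethylated half-ester 4 (not isolated), via bis(hydroxymethyl) acid 5 (not isolated)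
Conditions: LiN(i-Pr)2 (2.2 equiv), THF, −78 °C; CH2O (g), −78 °C; LiBH4 (3 equiv), −78 to 0 °C; aq. HCl, pH 3; PPTS (cat.), PhMe, 50 °C
Reagents that add atoms: none
Why: Ester enolate aldol addition to formaldehyde occurs at the only carbon α to an ester (the carboxylate-bearing C–H centre, later C5, is not enolised), LiBH4 then reduces the methyl ester but not the carboxylate so that this carbon (later C1) becomes C(CH2OH)2 and both enolate faces converge, and acid lactonisation can only use the CH2OH that is cis to the carboxyl on the dioxolane, which sets C1 from the preserved tartrate centre.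

Step 3
Reactants: 6 3-C-(hydroxymethyl)-2,3-O-isopropylidene-D-erythrono-1,4-lactone
Product: 8 3-C-(methoxycarbonyl)-2,3-O-isopropylidene-D-erythrono-1,4-lactone, via lactone acid 7 (not isolated)
Conditions: TEMPO (cat.), PhI(OAc)2, MeCN/H2O, rt; then Me3SiCHN2, PhMe/MeOH, 0 °C
Reagents that add atoms: water, O; (trimethylsilyl)diazomethane, C[Si](C)(C)C=[N+]=[N-]
Why: Nitroxyl-catalysed (TEMPO) oxidation of the primary alcohol through the aldehyde hydrate to the acid, then methyl ester formation with the diazoalkane, should leave both stereocentres alone, since C1 is quaternary and C5–H is not enolised under these near-neutral conditions.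

Step 4
Reactants: 8 3-C-(methoxycarbonyl)-2,3-O-isopropylidene-D-erythrono-1,4-lactone; 3 formaldehyde
Product: 10 1,5-O-isopropylidene-(1R,5R)-1,5-dihydroxy-3,7-dioxabicyclo[3.3.0]octane-2,6-dione, via hydroxymethyl lactone ester 9 (not isolated)
Conditions: LiN(i-Pr)2 (1.1 equiv), THF, −78 °C; CH2O (g), −78 to 0 °C; AcOH; then PPTS (cat.), PhMe, 50 °C
Reagents that add atoms: none
Why: Lactone enolate aldol with formaldehyde is followed by lactonisation of the new hydroxyl onto the neighbouring methyl ester; the enolate carbon C5 is a ring-fusion atom of the cis-fused dioxolane/γ-lactone, so the electrophile has to enter on the exo face where H stood (cis to the C1 ester), which sets the second quaternary centre and lets ring 1 close.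

Step 5
Reactants: 10 1,5-O-isopropylidene-(1R,5R)-1,5-dihydroxy-3,7-dioxabicyclo[3.3.0]octane-2,6-dione
Product: 11 (1R,5R)-1,5-dihydroxy-3,7-dioxabicyclo[3.3.0]octane-2,6-dione
Conditions: CF3CO2H/H2O (9:1), rt
Reagents that add atoms: none
Why: Acid hydrolysis of the isopropylidene acetal, the only acid-labile group (the lactones re-close if opened), involves no stereocentre.

Step 6
Reactants: 11 (1R,5R)-1,5-dihydroxy-3,7-dioxabicyclo[3.3.0]octane-2,6-dione
Product: 12 (1R,5R)-1,5-bis(trimethylsilyloxy)-3,7-dioxabicyclo[3.3.0]octane-2,6-dione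
Conditions: Me3SiCl, imidazole, DMF, rt
Reagents that add atoms: chlorotrimethylsilane, C[Si](C)(C)Cl
Why: Silylation of the two tertiary α-hydroxy-lactone hydroxyls with the smallest silyl chloride should give non-participating ethers that tolerate hydride and bromosilane.

Step 7
Reactants: 12 (1R,5R)-1,5-bis(trimethylsilyloxy)-3,7-dioxabicyclo[3.3.0]octane-2,6-dione
Product: 14 (1R,5R)-2,6-diacetoxy-1,5-bis(trimethylsilyloxy)-3,7-dioxabicyclo[3.3.0]octane, via bis(aluminium hemiacetal) 13 (not isolated)
Conditions: i-Bu2AlH (2.3 equiv), CH2Cl2, −78 °C; then pyridine, DMAP, Ac2O, −78 to 0 °C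
Reagents that add atoms: acetic anhydride, CC(=O)OC(C)=O
Why: In this one-pot reductive acetylation of lactones, i-Bu2AlH stops at the tetrahedral aluminium hemiacetal at −78 °C and Ac2O/pyridine/DMAP traps it as the α-acetoxy ether before ring opening; the anomeric configuration (a mixture) is irrelevant because it is erased in step 10.

Step 8
Reactants: 15 4-bromo-2-methoxyphenol
Product: 16 (4-bromo-2-methoxyphenoxy)(tert-butyl)dimethylsilane
Conditions: t-BuMe2SiCl, imidazole, DMF, rt
Reagents that add atoms: tert-butyldimethylsilyl chloride, CC(C)(C)[Si](C)(C)Cl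
Why: Standard silylation of a phenol gives a bulky silyl ether that should survive the organolithium and zinc chemistry.

Step 9
Reactants: 16 (4-bromo-2-methoxyphenoxy)(tert-butyl)dimethylsilane (two molecules per zinc atom)
Product: 18 bis[4-(tert-butyldimethylsilyloxy)-3-methoxyphenyl]zinc, via aryllithium 17 (not isolated)
Conditions: n-BuLi (1.0 equiv per 16), PhMe/n-Bu2O, −20 °C; ZnBr2 (0.5 equiv per 16), n-Bu2O, to rt; used as the solution
Reagents that add atoms: zinc dibromide, [Zn+2].[Br-].[Br-]; second molecule of 16 (supplies the second aryl group on zinc), COc1cc(Br)ccc1O[Si](C)(C)C(C)(C)C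
Why: Bromine–lithium exchange on two molecules of 16 followed by transmetalation of the two aryllithiums with one ZnBr2 should give the diarylzinc in a weakly coordinating solvent mixture that keeps the zinc Lewis acidic for step 10.

Step 10
Reactants: 14 (1R,5R)-2,6-diacetoxy-1,5-bis(trimethylsilyloxy)-3,7-dioxabicyclo[3.3.0]octane; 18 bis[4-(tert-butyldimethylsilyloxy)-3-methoxyphenyl]zinc
Product: 20 (1S,2R,5S,6R)-2,6-bis[4-(tert-butyldimethylsilyloxy)-3-methoxyphenyl]-1,5-bis(trimethylsilyloxy)-3,7-dioxabicyclo[3.3.0]octane, via dibromide 19 (not isolated)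
Conditions: Me3SiBr (2.5 equiv), CH2Cl2, 0 °C to rt, evaporate; then 18 (2.2 equiv), PhMe/n-Bu2O, 0 to 50 °C
Reagents that add atoms: none
Why: Me3SiBr converts both anomeric acetates into bromides 19 (the Me3Si ethers are inert to it), and ZnBr2/arylzinc ionises each C–Br bond to a five-membered oxocarbenium ion (C2=O3+ or C6=O7+) that is captured by aryl transfer from zinc, which is the known uncatalysed C-arylation of furanosyl halides with diarylzinc reagents. No ring is closed: both tetrahydrofuran rings are present in 14 and only the two C–aryl bonds are formed. The new stereocentres C2 and C6 are set by substrate control, the aryl group adding to the convex face of the cis-fused bicycle, which is the face of the C1 (or C5) OSiMe3 group, so that each aryl ends up cis to the neighbouring bridgehead oxygen as in the target. The selectivity needed is facial only, and it is secured by the fold of the bicyclo[3.3.0] skeleton, which buries the other face under the second ring, and by silyl ethers that cannot bridge to the cationic carbon as an acyloxy group would. C2 symmetry makes the two reacting carbons equivalent, so there is no regiochemical issue and the mono-arylated intermediate should react in the same sense. Because C1 and C5 are quaternary, the oxocarbenium ions have no hydrogen at the ring fusion and cannot collapse to an enol ether.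

Step 11
Reactants: 20 (1S,2R,5S,6R)-2,6-bis[4-(tert-butyldimethylsilyloxy)-3-methoxyphenyl]-1,5-bis(trimethylsilyloxy)-3,7-dioxabicyclo[3.3.0]octane
Product: 21 prinsepiol
Conditions: Bu4NF, AcOH, THF, 0 °C to rt
Reagents that add atoms: none
Why: Fluoride-induced desilylation should remove the two tertiary trimethylsilyl ethers and the two aryl silyl ethers, the AcOH buffer avoiding phenoxide oxidation, and no C–O or C–C bond of the bicycle is affected, so all four stereocentres are kept.

## Compound list

1 | dimethyl (4R,5R)-2,2-dimethyl-1,3-dioxolane-4,5-dicarboxylate (acetonide of dimethyl L-tartrate) | COC(=O)[C@@H]1OC(C)(C)O[C@H]1C(=O)OC | starting material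
2 | (4R,5R)-5-(methoxycarbonyl)-2,2-dimethyl-1,3-dioxolane-4-carboxylic acid | COC(=O)[C@@H]1OC(C)(C)O[C@H]1C(=O)O | intermediate
3 | formaldehyde (monomer from paraformaldehyde) | C=O | starting material
4 | (4R)-5-(hydroxymethyl)-5-(methoxycarbonyl)-2,2-dimethyl-1,3-dioxolane-4-carboxylic acid, both C5 epimers, dilithium salt in the flask (not isolated) | COC(=O)C1(CO)OC(C)(C)O[C@H]1C(=O)O | intermediate
5 | (4R)-5,5-bis(hydroxymethyl)-2,2-dimethyl-1,3-dioxolane-4-carboxylic acid (not isolated) | OCC1(CO)OC(C)(C)O[C@H]1C(=O)O | intermediate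
6 | 3-C-(hydroxymethyl)-2,3-O-isopropylidene-D-erythrono-1,4-lactone = (3aR,6aR)-6a-(hydroxymethyl)-2,2-dimethyldihydrofuro[3,4-d][1,3]dioxol-4(3aH)-one; cis-fused, CH2OH on the ring-fusion carbon β to C=O | OC[C@@]21OC(C)(C)O[C@H]1C(=O)OC2 | intermediate
7 | 3-C-carboxy-2,3-O-isopropylidene-D-erythrono-1,4-lactone (not isolated) | OC(=O)[C@@]21OC(C)(C)O[C@H]1C(=O)OC2 | intermediate
8 | 3-C-(methoxycarbonyl)-2,3-O-isopropylidene-D-erythrono-1,4-lactone | COC(=O)[C@@]21OC(C)(C)O[C@H]1C(=O)OC2 | intermediate
9 | 2-C-(hydroxymethyl)-3-C-(methoxycarbonyl)-2,3-O-isopropylidene-D-erythrono-1,4-lactone; CH2OH and CO2Me cis, both exo (not isolated) | COC(=O)[C@@]21OC(C)(C)O[C@@]1(CO)C(=O)OC2 | intermediate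
10 | 1,5-O-isopropylidene-(1R,5R)-1,5-dihydroxy-3,7-dioxabicyclo[3.3.0]octane-2,6-dione (bis-lactone with the dioxolane as third ring on C1–C5) | C1OC(=O)[C@@]23OC(C)(C)O[C@]13C(=O)OC2 | intermediate
11 | (1R,5R)-1,5-dihydroxy-3,7-dioxabicyclo[3.3.0]octane-2,6-dione | C1OC(=O)[C@]2(O)[C@@]1(O)C(=O)OC2 | intermediate
12 | (1R,5R)-1,5-bis(trimethylsilyloxy)-3,7-dioxabicyclo[3.3.0]octane-2,6-dione | C1OC(=O)[C@]2(O[Si](C)(C)C)[C@@]1(O[Si](C)(C)C)C(=O)OC2 | intermediate
13 | bis(diisobutylaluminium) alkoxide of (1R,5R)-1,5-bis(trimethylsilyloxy)-3,7-dioxabicyclo[3.3.0]octane-2,6-diol (not isolated) | CC(C)C[Al](CC(C)C)OC1OC[C@]2(O[Si](C)(C)C)C(O[Al](CC(C)C)CC(C)C)OC[C@]12O[Si](C)(C)C | intermediate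
14 | (1R,5R)-2,6-diacetoxy-1,5-bis(trimethylsilyloxy)-3,7-dioxabicyclo[3.3.0]octane, anomeric mixture at C2/C6 | CC(=O)OC1OC[C@]2(O[Si](C)(C)C)C(OC(C)=O)OC[C@]12O[Si](C)(C)C | intermediate
15 | 4-bromo-2-methoxyphenol | COc1cc(Br)ccc1O | starting material
16 | (4-bromo-2-methoxyphenoxy)(tert-butyl)dimethylsilane | COc1cc(Br)ccc1O[Si](C)(C)C(C)(C)C | intermediate
17 | [4-(tert-butyldimethylsilyloxy)-3-methoxyphenyl]lithium (not isolated) | [Li]c1ccc(O[Si](C)(C)C(C)(C)C)c(OC)c1 | intermediate
18 | bis[4-(tert-butyldimethylsilyloxy)-3-methoxyphenyl]zinc | COc1cc([Zn]c2ccc(O[Si](C)(C)C(C)(C)C)c(OC)c2)ccc1O[Si](C)(C)C(C)(C)C | intermediate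
19 | (1R,5R)-2,6-dibromo-1,5-bis(trimethylsilyloxy)-3,7-dioxabicyclo[3.3.0]octane, anomeric mixture (not isolated) | BrC1OC[C@]2(O[Si](C)(C)C)C(Br)OC[C@]12O[Si](C)(C)C | intermediate
20 | (1S,2R,5S,6R)-2,6-bis[4-(tert-butyldimethylsilyloxy)-3-methoxyphenyl]-1,5-bis(trimethylsilyloxy)-3,7-dioxabicyclo[3.3.0]octane | COc1cc([C@H]2OC[C@]3(O[Si](C)(C)C)[C@@H](c4ccc(O[Si](C)(C)C(C)(C)C)c(OC)c4)OC[C@]23O[Si](C)(C)C)ccc1O[Si](C)(C)C(C)(C)C | intermediate
21 | prinsepiol, (1S,2R,5S,6R)-2,6-bis(4-hydroxy-3-methoxyphenyl)-3,7-dioxabicyclo[3.3.0]octane-1,5-diol | COc1cc([C@H]2OC[C@]3(O)[C@@H](c4ccc(O)c(OC)c4)OC[C@]23O)ccc1O | target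

## Step count and risks

Total: 11 steps. Longest linear sequence: 9 steps (steps 1–7, 10, 11); steps 8 and 9 form the aryl branch.

Steps most likely to fail:

1. Step 10. The aryl group may be transferred to the face anti to the bridgehead OSiMe3 groups if these screen the convex face, which would give the C2/C6 epimers. The fallback sets out from 12 and returns at 20. Aryllithium 17 (2.2 equiv, THF, −78 °C) adds once to each lactone carbonyl of 12 to give the bis(hemiketal) F1. Et3SiH with Me3SiOTf (CH2Cl2, −78 °C) then reduces both hemiketals through the 2-aryl oxocarbenium ions to 20. Here hydride is the incoming group, so the face that nucleophiles prefer is taken by H and the aryl group is left on the other face. The sequence is the stereochemical complement of step 10 and would be used when step 10 delivers aryl to the wrong face.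

2. Step 2. The carboxylate-bearing dianion may form incompletely or react sluggishly with gaseous formaldehyde, and water-soluble material may be lost in the telescoped reduction and lactonisation. The fallback sets out from 2 and returns at 6. BH3·SMe2 (THF, 0 °C) reduces the acid of 2 but not the ester to give methyl 2,3-O-isopropylidene-L-threonate F2, and Swern oxidation gives the aldehyde ester F3. Aqueous formaldehyde with K2CO3 in MeOH hydroxymethylates the aldehyde α-carbon through the aldehyde enolate to the hydroxymethyl aldehyde F4 (either epimer). NaBH4 in the same flask reduces the aldehyde to the bis(hydroxymethyl) ester F5, which closes to 6 with PPTS. The carbon that becomes C(CH2OH)2 is now the one that carried the acid, and the other tartrate C–H centre keeps its configuration. By the C2 symmetry of 1, the lactone obtained is the same compound 6.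

3. Step 4. The lithium enolate of the bicyclic lactone may open the dioxolane by β-elimination before it is hydroxymethylated, or the congested exo face may react slowly with formaldehyde. The fallback sets out from 8 and returns at 10. Deprotonation with LiN(i-Pr)2 in the presence of Me3SiCl (THF, −78 °C) traps the enolate at once as the silyl ketene acetal F6. BnOCH2Cl with ZnBr2 (cat.) in CH2Cl2 alkylates F6 (Mukaiyama-type, exo face for the same ring-fusion reason) to the benzyloxymethyl lactone F7. Hydrogenolysis (H2, Pd/C, EtOAc) frees alcohol 9, which lactonises to 10.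

Further compounds
F1 | step 10 | (1R,5R)-2,6-bis[4-(tert-butyldimethylsilyloxy)-3-methoxyphenyl]-2,6-dihydroxy-1,5-bis(trimethylsilyloxy)-3,7-dioxabicyclo[3.3.0]octane, mixture at C2/C6 | COc1cc(C2(O)OC[C@]3(O[Si](C)(C)C)C(O)(c4ccc(O[Si](C)(C)C(C)(C)C)c(OC)c4)OC[C@]23O[Si](C)(C)C)ccc1O[Si](C)(C)C(C)(C)C
F2 | step 2 | methyl (4R,5S)-5-(hydroxymethyl)-2,2-dimethyl-1,3-dioxolane-4-carboxylate (methyl 2,3-O-isopropylidene-L-threonate) | COC(=O)[C@@H]1OC(C)(C)O[C@H]1CO
F3 | step 2 | methyl (4R,5R)-5-formyl-2,2-dimethyl-1,3-dioxolane-4-carboxylate | COC(=O)[C@@H]1OC(C)(C)O[C@H]1C=O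
F4 | step 2 | methyl (4R)-5-formyl-5-(hydroxymethyl)-2,2-dimethyl-1,3-dioxolane-4-carboxylate, both C5 epimers | COC(=O)[C@@H]1OC(C)(C)OC1(CO)C=O
F5 | step 2 | methyl (4R)-5,5-bis(hydroxymethyl)-2,2-dimethyl-1,3-dioxolane-4-carboxylate | COC(=O)[C@@H]1OC(C)(C)OC1(CO)CO
F6 | step 4 | trimethylsilyl ketene acetal of 8 (C=C between the former C5 and the lactone carbonyl carbon, OSiMe3 on the latter) | COC(=O)[C@]12OC(C)(C)OC1=C(O[Si](C)(C)C)OC2
F7 | step 4 | 2-C-(benzyloxymethyl)-3-C-(methoxycarbonyl)-2,3-O-isopropylidene-D-erythrono-1,4-lactone | COC(=O)[C@@]21OC(C)(C)O[C@@]1(COCc3ccccc3)C(=O)OC2
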